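**Remark on the chemistry.** Ring positions are counted in each benzoate ring from the carbonyl-bearing carbon (C1) through the ortho-hydroxyl carbon (C2). Compounds 1, 2, 7 and 18 and all reagents are taken to be purchasable. The structures of the diazo enone, the siloxyalkyne and the benzannulation product were checked atom by atom against the mechanism and need no correction. The one change of design is the access to the diazo enone: it is made by diazo transfer to a methyl ketone, not by acylating diazomethane.

## Structural features

The target is a linear tridepside without any stereocentre. Three 2-hydroxy-6-methylbenzoyl units (rings A, B, C) are joined by two aryl ester bonds, from the ring A C1 carbonyl to the ring B C4 oxygen and from the ring B C1 carbonyl to the ring C C4 oxygen, and ring C ends in a free C1 carboxylic acid. Rings B and C are orsellinate units (C2 hydroxyl, hydrogen at C3 and C5, C6 methyl). Ring A is pentasubstituted, with hydroxyls at C2 and C4, an acetoxy group at C5 and the methyl at C6. Since nothing is chiral, no stereocentres stand next to each other, and the problem is purely regiochemical: six phenolic oxygens and three carboxyl carbons must each end up acylated, free or protected in the right place. The fragile groups are the two depside esters and the aryl acetate, all active esters that hydroxide, alkoxide, amines or basic fluoride cleave or transesterify. In addition the C5 acetate can migrate to the neighbouring C4 hydroxyl under base, ring A is an oxidation-prone hydroxyquinol once its phenols are free, and the ring C acid decarboxylates on heating. The real difficulty lies in ring A (one acetate on one of three oxygens, the C5 oxygen wedged between C4–O and the C6 methyl) and in esterifying hindered 2,6-disubstituted benzoic acids with specific phenols, with a neutral last step. The key step uses the ring C pattern (C1 carboxyl between the C2 hydroxyl and the C6 methyl, hydrogen at C3 and C5, C4 oxygen meta to C2). This maps onto a vinylketene (ketene carbon = C2, then C5, C6, C1) and an ynol ether (C3, C4), so that bonds C1–C2, C2–C3 and C4–C5 form in one operation and the two oxygens arrive differentiated.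

## Logic of the disconnections

31 to 30: the three benzyl–oxygen bonds are cut (ring A C2–O and C4–O ethers, ring C carboxylate). All three fall in one neutral hydrogenolysis, which is the only kind of final step the acetate and the depside esters tolerate. The demand is that every other group of 31 is already in place in 30.

30 to 28 + 17: the ester bond between the ring B C1 carbonyl and the ring C C4 oxygen is cut. This divides the molecule into a two-ring acid and a one-ring phenol of similar effort. The forward acylation must choose the C4 hydroxyl of 17 over its chelated C2 hydroxyl, and activated 28 must not acylate its own ring B hydroxyl.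

28 to 27, then 27 to 25 + 18: the ring B carboxyl is traced to a formyl group, and the ester bond between the ring A C1 carbonyl and the ring B C4 oxygen is cut. A formyl group is a carboxyl that needs no protecting group and cannot be activated by mistake, and 18 is purchasable. The demands are selective acylation of the non-chelated C4 hydroxyl of 18 and an aldehyde oxidation that leaves acetate and aryl ester alone.

25 to 24 to 22: the bond between ring A C1 and its carboxyl carbon is cut (formyl introduction, then oxidation). This leaves an arene with only two free positions. Electrophilic substitution must enter next to the methyl, para to one benzyloxy group, and not between the two benzyloxy groups.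

22 to 21 to 19 to 18: the acetyl–oxygen bond is cut, the ring A C5–O bond is traced to the formyl carbon of 19 by a Baeyer–Villiger exchange of C–C for C–O, and the benzyl ethers are removed. The C5 oxygen thus appears as the only free phenol of the ring, which solves the acetate placement, and rings A and B come from the same aldehyde 18. The demand is aryl (not hydride) migration in the oxidation.

17 to 15: the C3–Si bond and the C4 O–Si bond are cut. Both silyl groups are spectators that come with the alkyne partner; their removal must spare the benzyl ester.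

15 to 6 + 10: the ring C bonds C1–C2, C2–C3 and C4–C5 are cut. Ring C falls to two acyclic components that fix every substituent by their connectivity. The forward step demands that the silyl-bearing alkyne carbon bonds to the ketene carbonyl carbon, and that the alkene geometry of 6 lets the 6π closure proceed.

6 to 3, then 3 to 1 + 2: the diazo group is removed from C5 (a C–H to C=N2 exchange) and the C2=C3 alkene is cut by a Wittig disconnection. The diazo-transfer route is preferred to cutting C4–C5 back to an acid chloride and diazomethane, because that route is hazardous and the dipole adds to electron-poor alkenes. The demands are kinetic enolisation at the acetyl methyl of 3 and E-selective olefination.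

10 to 7: the alkynyl C–O bond and the O–Si bond are cut. The acetylide must be oxygenated without loss of its C-silyl group, and the ynolate must be silylated on oxygen.

## Other disconnections considered

Alternative 1: Ring B is cut at C1–C6 together with the ester bond from the ring B carbonyl to the ring C oxygen.
- **Forward step:** diketo-dioxinone A1 is heated with the ring C phenol A2. The dioxinone fragments to an acylketene, which the phenol traps to give aryl trioxooctanoate A3. An amine-promoted aldol of chain C2 onto the C7 ketone and dehydration then give didepside A4.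
- **In favour:** the depside bond and ring B form in one pot without activating a hindered benzoic acid, and A4 carries the ring B C4 hydroxyl free for the next acylation.
- **Against:** A3 is an aryl ester of a polyketo acid, so lactonisation to a hydroxypyranone with expulsion of A2, or aminolysis, can compete with the C-cyclisation. A2 is a deactivated phenol and a mediocre ketene trap. A1 and the differentiated A2 each need several steps.
- **Comparison:** on structure it is the better use of a ring-forming step, since it makes a joint of the molecule, whereas the chosen step makes the simplest ring. It also avoids the oxidation and the hydroxy-acid coupling of steps 12 and 13, which is a point in its favour. On mechanism the chosen plan is safer, because its cascade carries only a stable benzyl ester. Step economy is about equal.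

Alternative 2: Ring A is cut at C1–C6 and C3–C4.
- **Forward step:** the enolate of A5 adds to alkoxycrotonate A6, and Claisen closure gives cyclohexanedione A7, which is oxidised later to resorcylate A8.
- **In favour:** the C5 oxygen is placed by construction, with no regiochemical question of the kind that step 9 raises. This is better than the chosen plan on that point. The inputs are cheap and the C5 oxygen is differentiated from the start.
- **Against:** A7 needs an oxidative aromatisation that keeps the C5 alkoxy group. The redox-neutral path, loss of that group as its alcohol across C5–C6, would lead to A9, which lacks the oxygen the route was built to install. The ether also forbids quinone oxidants. A6 is a donor-substituted, beta-branched acceptor and a sluggish Michael partner. Benzylation, ether cleavage, acetylation and ester cleavage still follow.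
- **Comparison:** it addresses the hardest ring, which the chosen key step does not. Neither plan has a stereochemical issue (equal). On mechanism and on step count for ring A the chosen sequence (steps 6 to 10) should be the more secure and the shorter.

Alternative 3: Ring A is cut at C1–C2 and C5–C6 on the complete B–C scaffold.
- **Forward step:** siloxyfuran A10 adds across aryl butynoate A11. The bridged adduct A12 opens at the ketal carbon and tautomerises to A13, with a C2 silyl ether, a C4 benzyl ether and a free C5 hydroxyl.
- **In favour:** it is the most convergent of all. The three ring A oxygens are differentiated in one step with exactly the C5 hydroxyl free for acetylation. The polarity is matched (furan C5 to the methyl-bearing alkyne carbon). The sensitive hydroxyquinol appears late. On these structural points it is better than the chosen plan.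
- **Against:** A10 is a labile, doubly activated furan. A butynoate is a poor dienophile, so heating or a Lewis acid would be needed in the presence of the aryl esters of A11. The later silyl ether cleavage must spare a neighbouring aryl acetate.
- **Comparison:** the benzannulation of the chosen plan is the better-understood reaction. Step economy would be equal or slightly better for this alternative if the cycloaddition worked.

Key step: step 4

## Route

Step 1
Reactants: 1 butane-2,3-dione; 2 benzyl (triphenylphosphoranylidene)acetate
Product: 3 benzyl (E)-3-methyl-4-oxopent-2-enoate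
Conditions: 1 (2 equiv), CH2Cl2, 0 °C to rt
Reagents that add atoms: none
Why: Wittig olefination of one carbonyl of the symmetrical 1,2-diketone by the ester-stabilised ylide; the excess of 1 suppresses a second olefination, and the stabilised ylide should place acetyl and ester trans (E).

Step 2
Reactants: 3 benzyl (E)-3-methyl-4-oxopent-2-enoate
Product: 6 benzyl (E)-5-diazo-3-methyl-4-oxopent-2-enoate, via lithium enolate 4 (not isolated), via trifluoroacetyl diketone 5 (not isolated)
Conditions: LiN(SiMe3)2, THF, −78 °C; CF3CO2CH2CF3, −78 °C; aq. HCl work-up; then 4-AcNHC6H4SO2N3, Et3N, H2O (1 equiv), MeCN, rt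
Reagents that add atoms: 4-acetamidobenzenesulfonyl azide CC(=O)Nc1ccc(cc1)S(=O)(=O)N=[N+]=[N-] (the two nitrogens of 6); 2,2,2-trifluoroethyl trifluoroacetate FC(F)(F)COC(=O)C(F)(F)F (trifluoroacetyl group of 5 only, lost again)
Why: Detrifluoroacetylative (Regitz-type) diazo transfer: kinetic deprotonation of the acetyl methyl, C-trifluoroacetylation to the activated 1,3-diketone 5, then transfer of N2 from the sulfonyl azide with loss of the trifluoroacetyl group as the N-acylsulfonamide; no diazomethane is needed, which removes both its hazard and its dipolar addition to the electron-poor alkene.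

Step 3
Reactants: 7 ethynyltrimethylsilane
Product: 10 triisopropyl{[(trimethylsilyl)ethynyl]oxy}silane, via lithium acetylide 8 (not isolated), via lithium ynolate 9 (not isolated)
Conditions: n-BuLi, THF, −78 °C; LiOOt-Bu (from t-BuOOH and LiN(SiMe3)2, THF, −78 °C), −78 to 0 °C; then i-Pr3SiOSO2CF3, −78 to 0 °C
Reagents that add atoms: tert-butyl hydroperoxide CC(C)(C)OO (the oxygen atom); triisopropylsilyl trifluoromethanesulfonate CC(C)[Si](OS(=O)(=O)C(F)(F)F)(C(C)C)C(C)C
Why: Oxygenation of a lithium acetylide by a lithium alkyl peroxide (carbon attacks the O–O bond) gives ynolate 9, and the bulky, hard silyl triflate should react at oxygen and not at the silyl-bearing carbon; the C-silyl group makes 10 storable and later occupies ring C C3.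

Step 4
Reactants: 6 benzyl (E)-5-diazo-3-methyl-4-oxopent-2-enoate; 10 triisopropyl{[(trimethylsilyl)ethynyl]oxy}silane
Product: 15 benzyl 2-hydroxy-6-methyl-4-(triisopropylsilyloxy)-3-(trimethylsilyl)benzoate, via vinylketene 11 (not isolated), via vinylcyclobutenone 12 (not isolated), via dienylketene 13 (not isolated), via cyclohexadienone 14 (not isolated)
Conditions: 10 (1.3 equiv), hν (365 nm), degassed ClCH2CH2Cl, rt; then 80 °C
Reagents that add atoms: none
Why: Irradiation expels N2 from 6 and the alkenyl group migrates (photochemical Wolff rearrangement) to give vinylketene 11. The electron-rich ynol ether 10 adds across the ketene C=C in a regioselective [2+2] cycloaddition, its silyl-bearing nucleophilic carbon bonding to the ketene carbonyl carbon (ring C C2–C3) and its oxygen-bearing carbon to the ketene alpha carbon (C4–C5), which closes the four-membered ring of 12. On heating, conrotatory 4π opening of 12 gives dienylketene 13, and a thermal disrotatory 6π electrocyclisation joins the ketene carbon to the ester-bearing alkene terminus (C1–C2); this closure makes ring C, and enolisation of 14 gives the phenol. The closest known reaction type is the second-generation Danheiser benzannulation of alpha-diazo enones with siloxyalkynes; the ester on the vinylketene terminus is the new feature of the substrate. No stereocentre results, because the sp3 carbons of 12 and 14 are lost on ring opening and tautomerisation. The step needs the two oxygens meta on the new ring, which the polarisation of 10 (oxygen lone pair pushing density onto the silylated carbon) and of the ketene (electrophilic at the carbonyl carbon) secures, and it needs 10 to react with the ketene and not with the enoate of 6, which the far higher electrophilicity of the ketene secures. The E geometry of 6 keeps hydrogen, not the ester, on the inside of the closing terminus and keeps the ester carbonyl away from the ketene carbon. The opening of 12 is reversible, so whichever dienylketene geometry forms first, the reactive isomer 13 is drained by the irreversible electrocyclisation.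

Step 5
Reactants: 15 benzyl 2-hydroxy-6-methyl-4-(triisopropylsilyloxy)-3-(trimethylsilyl)benzoate
Product: 17 benzyl 2,4-dihydroxy-6-methylbenzoate, via C-desilylated silyl ether 16 (not isolated)
Conditions: CF3CO2H, CH2Cl2, 0 °C to rt; evaporate; then Bu4NF, THF, 0 °C; aq. NH4Cl
Reagents that add atoms: none
Why: Acid-promoted ipso-protodesilylation of the aryl–SiMe3 bond, very fast at a carbon flanked by two oxygen substituents, followed by fluoride cleavage of the aryl silyl ether; the benzyl ester is inert to both reagents.

Step 6
Reactants: 18 2,4-dihydroxy-6-methylbenzaldehyde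
Product: 19 2,4-bis(benzyloxy)-6-methylbenzaldehyde
Conditions: BnBr (2.5 equiv), K2CO3, DMF, 60 °C
Reagents that add atoms: benzyl bromide BrCc1ccccc1
Why: Williamson etherification of both phenols; the hydrogen-bonded C2 hydroxyl needs the polar solvent and warming to go to completion.

Step 7
Reactants: 19 2,4-bis(benzyloxy)-6-methylbenzaldehyde
Product: 21 2,4-bis(benzyloxy)-6-methylphenol, via aryl formate 20 (not isolated)
Conditions: mCPBA, CH2Cl2, 0 °C to rt; then K2CO3 (cat.), MeOH, rt
Reagents that add atoms: 3-chloroperoxybenzoic acid OOC(=O)c1cccc(Cl)c1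
Why: Baeyer–Villiger (Dakin-type) oxidation: the electron-rich dialkoxyaryl group migrates in the Criegee intermediate to give formate 20, which is transesterified to the phenol; the former formyl position becomes the future ring A C5 oxygen, the only free phenol of the ring.

Step 8
Reactants: 21 2,4-bis(benzyloxy)-6-methylphenol
Product: 22 2,4-bis(benzyloxy)-6-methylphenyl acetate
Conditions: Ac2O, pyridine, DMAP (cat.), CH2Cl2, rt
Reagents that add atoms: acetic anhydride CC(=O)OC(C)=O
Why: Acylation of the phenol under nucleophilic catalysis; the acetate is the group required in the target and also stabilises the oxidation-prone hydroxyquinol diether.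

Step 9
Reactants: 22 2,4-bis(benzyloxy)-6-methylphenyl acetate
Product: 24 5-acetoxy-2,4-bis(benzyloxy)-6-methylbenzaldehyde, via iminium chloride 23 (not isolated)
Conditions: POCl3, DMF, 0 to 70 °C; then aq. NaOAc, rt
Reagents that add atoms: N,N-dimethylformamide CN(C)C=O (formyl carbon); water O (carbonyl oxygen)
Why: Vilsmeier–Haack formylation: the chloroiminium ion should attack the carbon next to the methyl, para to one benzyloxy group and ortho to the other, since resorcinol diethers are substituted there in preference to the carbon between the two alkoxy groups; hydrolysis of 23 gives the aldehyde, and the aryl acetate survives the non-nucleophilic medium and the weakly acidic work-up.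

Step 10
Reactants: 24 5-acetoxy-2,4-bis(benzyloxy)-6-methylbenzaldehyde
Product: 25 5-acetoxy-2,4-bis(benzyloxy)-6-methylbenzoic acid
Conditions: NaClO2, NaH2PO4, 2-methylbut-2-ene, t-BuOH/THF/H2O, 0 °C to rt
Reagents that add atoms: sodium chlorite [Na+].[O-]Cl=O
Why: Pinnick oxidation (chlorous acid, hypochlorite scavenged by the alkene) converts the hindered aldehyde into the acid at about pH 4, where the aryl acetate and the benzyl ethers are stable.

Step 11
Reactants: 25 5-acetoxy-2,4-bis(benzyloxy)-6-methylbenzoic acid; 18 2,4-dihydroxy-6-methylbenzaldehyde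
Product: 27 4-formyl-3-hydroxy-5-methylphenyl 5-acetoxy-2,4-bis(benzyloxy)-6-methylbenzoate, via mixed anhydride 26 (not isolated)
Conditions: (CF3CO)2O, toluene, 0 °C to rt; aq. NaHCO3 wash
Reagents that add atoms: none
Why: Esterification through the mixed trifluoroacetic anhydride 26: the hindered, electron-rich aroyl trifluoroacetate reacts as an acylium-type electrophile with the free C4 hydroxyl of 18, while the C2 hydroxyl is tied up in a hydrogen bond to the formyl group; the acidic medium excludes acetyl migration, and any aryl trifluoroacetate is hydrolysed in the bicarbonate wash.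

Step 12
Reactants: 27 4-formyl-3-hydroxy-5-methylphenyl 5-acetoxy-2,4-bis(benzyloxy)-6-methylbenzoate
Product: 28 4-{[5-acetoxy-2,4-bis(benzyloxy)-6-methylbenzoyl]oxy}-2-hydroxy-6-methylbenzoic acid
Conditions: NaClO2, NaH2PO4, 2-methylbut-2-ene, t-BuOH/THF/H2O, 0 °C to rt
Reagents that add atoms: sodium chlorite [Na+].[O-]Cl=O
Why: Pinnick oxidation of the salicylaldehyde-type formyl group; the phenol-bearing ring is deactivated by the formyl and aroyloxy groups and the alkene removes hypochlorite, so ring chlorination is not expected, and both aryl esters are stable at this pH.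

Step 13
Reactants: 28 4-{[5-acetoxy-2,4-bis(benzyloxy)-6-methylbenzoyl]oxy}-2-hydroxy-6-methylbenzoic acid; 17 benzyl 2,4-dihydroxy-6-methylbenzoate
Product: 30 benzyl 4-[(4-{[5-acetoxy-2,4-bis(benzyloxy)-6-methylbenzoyl]oxy}-2-hydroxy-6-methylbenzoyl)oxy]-2-hydroxy-6-methylbenzoate, via mixed anhydride 29 (not isolated)
Conditions: (CF3CO)2O, toluene, 0 °C to rt; aq. NaHCO3 wash
Reagents that add atoms: none
Why: Mixed-anhydride esterification as in step 11: activated 29 should acylate the only non-chelated phenol present, the C4 hydroxyl of 17, because the C2 hydroxyls of 17 and of 28 are hydrogen-bonded to their ortho carbonyl groups and are poor nucleophiles.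

Step 14
Reactants: 30 benzyl 4-[(4-{[5-acetoxy-2,4-bis(benzyloxy)-6-methylbenzoyl]oxy}-2-hydroxy-6-methylbenzoyl)oxy]-2-hydroxy-6-methylbenzoate
Product: 31 4-[(4-{[5-acetoxy-2,4-dihydroxy-6-methylbenzoyl]oxy}-2-hydroxy-6-methylbenzoyl)oxy]-2-hydroxy-6-methylbenzoic acid (CNP0154030.0)
Conditions: H2 (1 atm), Pd/C (10%), EtOAc, rt
Reagents that add atoms: none
Why: Heterogeneous hydrogenolysis cleaves the two benzyl ethers and the benzyl ester under neutral conditions in a non-nucleophilic solvent, so neither depside ester nor the acetate (which could migrate to the neighbouring C4 hydroxyl under base) is touched.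

## Compound list

1 | butane-2,3-dione | CC(=O)C(C)=O | starting material
2 | benzyl (triphenylphosphoranylidene)acetate | O=C(C=P(c1ccccc1)(c1ccccc1)c1ccccc1)OCc1ccccc1 | starting material
3 | benzyl (E)-3-methyl-4-oxopent-2-enoate | C/C(C(C)=O)=C\C(=O)OCc1ccccc1 | intermediate
4 | lithium (3E)-5-(benzyloxy)-3-methyl-5-oxopenta-1,3-dien-2-olate (lithium enolate of 3) | [Li+].[O-]C(=C)/C(C)=C/C(=O)OCc1ccccc1 | intermediate (not isolated)
5 | benzyl (E)-7,7,7-trifluoro-3-methyl-4,6-dioxohept-2-enoate | C/C(C(=O)CC(=O)C(F)(F)F)=C\C(=O)OCc1ccccc1 | intermediate (not isolated)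
6 | benzyl (E)-5-diazo-3-methyl-4-oxopent-2-enoate | C/C(C(=O)C=[N+]=[N-])=C\C(=O)OCc1ccccc1 | intermediate
7 | ethynyltrimethylsilane (trimethylsilylacetylene) | C#C[Si](C)(C)C | starting material
8 | lithium (trimethylsilyl)acetylide | [Li]C#C[Si](C)(C)C | intermediate (not isolated)
9 | lithium 2-(trimethylsilyl)ethynolate | [Li+].[O-]C#C[Si](C)(C)C | intermediate (not isolated)
10 | triisopropyl{[(trimethylsilyl)ethynyl]oxy}silane | C[Si](C)(C)C#CO[Si](C(C)C)(C(C)C)C(C)C | intermediate
11 | benzyl (2E)-3-methyl-5-oxopenta-2,4-dienoate (vinylketene) | O=C=C/C(C)=C/C(=O)OCc1ccccc1 | intermediate (not isolated)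
12 | benzyl (E)-3-[4-oxo-2-(triisopropylsilyloxy)-3-(trimethylsilyl)cyclobut-2-en-1-yl]but-2-enoate (racemic) | C/C(=C\C(=O)OCc1ccccc1)C1C(=O)C([Si](C)(C)C)=C1O[Si](C(C)C)(C(C)C)C(C)C | intermediate (not isolated)
13 | benzyl (2E,4E)-3-methyl-7-oxo-5-(triisopropylsilyloxy)-6-(trimethylsilyl)hepta-2,4,6-trienoate (dienylketene; ketene carbon and C3 cis across C4=C5) | O=C=C([Si](C)(C)C)/C(O[Si](C(C)C)(C(C)C)C(C)C)=C\C(C)=C\C(=O)OCc1ccccc1 | intermediate (not isolated)
14 | benzyl 2-methyl-6-oxo-4-(triisopropylsilyloxy)-5-(trimethylsilyl)cyclohexa-2,4-diene-1-carboxylate (racemic) | CC1=CC(O[Si](C(C)C)(C(C)C)C(C)C)=C([Si](C)(C)C)C(=O)C1C(=O)OCc1ccccc1 | intermediate (not isolated)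
15 | benzyl 2-hydroxy-6-methyl-4-(triisopropylsilyloxy)-3-(trimethylsilyl)benzoate | Cc1cc(O[Si](C(C)C)(C(C)C)C(C)C)c([Si](C)(C)C)c(O)c1C(=O)OCc1ccccc1 | intermediate
16 | benzyl 2-hydroxy-6-methyl-4-(triisopropylsilyloxy)benzoate | Cc1cc(O[Si](C(C)C)(C(C)C)C(C)C)cc(O)c1C(=O)OCc1ccccc1 | intermediate (not isolated)
17 | benzyl 2,4-dihydroxy-6-methylbenzoate | Cc1cc(O)cc(O)c1C(=O)OCc1ccccc1 | intermediate
18 | 2,4-dihydroxy-6-methylbenzaldehyde | Cc1cc(O)cc(O)c1C=O | starting material
19 | 2,4-bis(benzyloxy)-6-methylbenzaldehyde | Cc1cc(OCc2ccccc2)cc(OCc2ccccc2)c1C=O | intermediate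
20 | 2,4-bis(benzyloxy)-6-methylphenyl formate | O=COc1c(C)cc(OCc2ccccc2)cc1OCc1ccccc1 | intermediate (not isolated)
21 | 2,4-bis(benzyloxy)-6-methylphenol | Oc1c(C)cc(OCc2ccccc2)cc1OCc1ccccc1 | intermediate
22 | 2,4-bis(benzyloxy)-6-methylphenyl acetate | CC(=O)Oc1c(C)cc(OCc2ccccc2)cc1OCc1ccccc1 | intermediate
23 | N-{[3-acetoxy-4,6-bis(benzyloxy)-2-methylphenyl]methylidene}-N-methylmethanaminium chloride | CC(=O)Oc1c(C)c(C=[N+](C)C)c(OCc2ccccc2)cc1OCc1ccccc1.[Cl-] | intermediate (not isolated)
24 | 5-acetoxy-2,4-bis(benzyloxy)-6-methylbenzaldehyde (= 4,6-bis(benzyloxy)-3-formyl-2-methylphenyl acetate) | CC(=O)Oc1c(C)c(C=O)c(OCc2ccccc2)cc1OCc1ccccc1 | intermediate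
25 | 5-acetoxy-2,4-bis(benzyloxy)-6-methylbenzoic acid | CC(=O)Oc1c(C)c(C(=O)O)c(OCc2ccccc2)cc1OCc1ccccc1 | intermediate
26 | 5-acetoxy-2,4-bis(benzyloxy)-6-methylbenzoic trifluoroacetic anhydride | CC(=O)Oc1c(C)c(C(=O)OC(=O)C(F)(F)F)c(OCc2ccccc2)cc1OCc1ccccc1 | intermediate (not isolated)
27 | 4-formyl-3-hydroxy-5-methylphenyl 5-acetoxy-2,4-bis(benzyloxy)-6-methylbenzoate | CC(=O)Oc1c(C)c(C(=O)Oc2cc(C)c(C=O)c(O)c2)c(OCc2ccccc2)cc1OCc1ccccc1 | intermediate
28 | 4-{[5-acetoxy-2,4-bis(benzyloxy)-6-methylbenzoyl]oxy}-2-hydroxy-6-methylbenzoic acid | CC(=O)Oc1c(C)c(C(=O)Oc2cc(C)c(C(=O)O)c(O)c2)c(OCc2ccccc2)cc1OCc1ccccc1 | intermediate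
29 | mixed anhydride of 28 with trifluoroacetic acid | CC(=O)Oc1c(C)c(C(=O)Oc2cc(C)c(C(=O)OC(=O)C(F)(F)F)c(O)c2)c(OCc2ccccc2)cc1OCc1ccccc1 | intermediate (not isolated)
30 | benzyl 4-[(4-{[5-acetoxy-2,4-bis(benzyloxy)-6-methylbenzoyl]oxy}-2-hydroxy-6-methylbenzoyl)oxy]-2-hydroxy-6-methylbenzoate | CC(=O)Oc1c(C)c(C(=O)Oc2cc(C)c(C(=O)Oc3cc(C)c(C(=O)OCc4ccccc4)c(O)c3)c(O)c2)c(OCc2ccccc2)cc1OCc1ccccc1 | intermediate
31 | 4-[(4-{[5-acetoxy-2,4-dihydroxy-6-methylbenzoyl]oxy}-2-hydroxy-6-methylbenzoyl)oxy]-2-hydroxy-6-methylbenzoic acid (CNP0154030.0) | CC(=O)Oc1c(O)cc(O)c(C(=O)Oc2cc(C)c(C(=O)Oc3cc(C)c(C(=O)O)c(O)c3)c(O)c2)c1C | target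

## Step count and least certain steps

Total step count: 14. Longest linear sequence: 9 steps (steps 6 to 14, from 18 to 31). The ring C branch (steps 1, 2, 4, 5) and the alkyne branch (step 3) join it at step 13.

**Step 4 (key step).**
- **Risk:** photochemical E/Z isomerisation of the enoate before or after the Wolff rearrangement would bring the ester cis to the ketene, where oxa-6π closure onto the ester carbonyl (pyranone formation) competes with the [2+2] addition. Ketene dimerisation, or acylation of the product phenol by the ketene, would also lower the return.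
- **Fallback:** ring C would be taken from the aromatic pool. It sets out from 19 and comes back at 17. Pinnick oxidation of 19 (NaClO2, NaH2PO4, 2-methylbut-2-ene) should give 2,4-bis(benzyloxy)-6-methylbenzoic acid F1. Hydrogenolysis (H2, Pd/C, EtOAc) should give 2,4-dihydroxy-6-methylbenzoic acid F2. Selective alkylation of the carboxylate (BnBr, KHCO3, DMF, rt), which leaves the phenols protonated, should give 17.

**Step 2.**
- **Risk:** conjugate addition of the enolate to the doubly activated alkene of unreacted 3 (oligomerisation) during enolate generation, and slow dipolar addition of the diazo group of 6 to its own electron-poor alkene on concentration or storage.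
- **Fallback:** the acylation route, setting out from 2 and coming back at 6. Wittig reaction of 2 with tert-butyl pyruvate should give 4-benzyl 1-tert-butyl (E)-2-methylbut-2-enedioate F3. CF3CO2H in CH2Cl2 should give (E)-4-(benzyloxy)-2-methyl-4-oxobut-2-enoic acid F4. Oxalyl chloride with catalytic DMF should give benzyl (E)-4-chloro-3-methyl-4-oxobut-2-enoate F5. Acylation of (trimethylsilyl)diazomethane with F5 at 0 °C (Arndt–Eistert first stage, the silyl group leaving as the chloride) should give 6.

**Step 3.**
- **Risk:** attack of the peroxide or of the tert-butoxide by-product at silicon (desilylation of the acetylide) in place of oxygenation at carbon, or partial C-silylation of the ambident ynolate.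
- **Fallback:** no numbered compound can serve as its origin. It sets out from purchased ethoxyacetylene in place of 7 and comes back at 9. Lithiation (n-BuLi) and silylation (Me3SiCl) should give (ethoxyethynyl)trimethylsilane F6. Thermolysis at about 120 °C (retro-ene loss of ethene) should give (trimethylsilyl)ketene F7. Deprotonation of F7 with n-BuLi in THF at −100 °C should give ynolate 9, which is silylated as in step 3 to 10.

**Step 9.**
- **Risk:** attack of the bulky chloroiminium ion at the carbon between the two benzyloxy groups in place of the doubly flanked carbon next to the methyl, or no substitution at that hindered carbon, with loss of the acetate on forcing.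
- **Fallback:** halogenation and carboxylation with a small electrophile. It sets out from 21 and comes back at 25.
  - Silylation (i-Pr3SiCl, imidazole, DMF) should give [2,4-bis(benzyloxy)-6-methylphenoxy]triisopropylsilane F8.
  - Para-selective bromination (N-bromosuccinimide, MeCN, 0 °C) should give [4,6-bis(benzyloxy)-3-bromo-2-methylphenoxy]triisopropylsilane F9.
  - Bromine–lithium exchange (n-BuLi, THF, −78 °C) should give [4,6-bis(benzyloxy)-2-methyl-3-(triisopropylsilyloxy)phenyl]lithium F10.
  - Quenching F10 with CO2 should give 2,4-bis(benzyloxy)-6-methyl-5-(triisopropylsilyloxy)benzoic acid F11.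
  - Bu4NF in THF should give 2,4-bis(benzyloxy)-5-hydroxy-6-methylbenzoic acid F12.
  - Acetylation (Ac2O, pyridine, then aqueous work-up to hydrolyse the mixed anhydride) should give 25.

**Step 13.**
- **Risk:** self-acylation of the activated hydroxy acid (oligomeric salicylide-type esters through the ring B C2 hydroxyl) competing with acylation of 17, or partial debenzylation of ring A by the trifluoroacetic acid formed.
- **Fallback:** protection of the ring B hydroxyl and a carbodiimide coupling. It sets out from 27 and comes back at 31.
  - Mitsunobu benzylation (BnOH, PPh3, diisopropyl azodicarboxylate, THF) should give 3-(benzyloxy)-4-formyl-5-methylphenyl 5-acetoxy-2,4-bis(benzyloxy)-6-methylbenzoate F13.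
  - Pinnick oxidation should give 4-{[5-acetoxy-2,4-bis(benzyloxy)-6-methylbenzoyl]oxy}-2-(benzyloxy)-6-methylbenzoic acid F14.
  - Coupling with 17 (N-(3-dimethylaminopropyl)-N′-ethylcarbodiimide hydrochloride, DMAP, CH2Cl2) should give benzyl 4-[(4-{[5-acetoxy-2,4-bis(benzyloxy)-6-methylbenzoyl]oxy}-2-(benzyloxy)-6-methylbenzoyl)oxy]-2-hydroxy-6-methylbenzoate F15.
  - Hydrogenolysis as in step 14 should give 31.

## Further compounds

F1 | step 4 | 2,4-bis(benzyloxy)-6-methylbenzoic acid | Cc1cc(OCc2ccccc2)cc(OCc2ccccc2)c1C(=O)O
F2 | step 4 | 2,4-dihydroxy-6-methylbenzoic acid | Cc1cc(O)cc(O)c1C(=O)O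
F3 | step 2 | 4-benzyl 1-tert-butyl (E)-2-methylbut-2-enedioate | C/C(C(=O)OC(C)(C)C)=C\C(=O)OCc1ccccc1
F4 | step 2 | (E)-4-(benzyloxy)-2-methyl-4-oxobut-2-enoic acid | C/C(C(=O)O)=C\C(=O)OCc1ccccc1
F5 | step 2 | benzyl (E)-4-chloro-3-methyl-4-oxobut-2-enoate | C/C(C(Cl)=O)=C\C(=O)OCc1ccccc1
F6 | step 3 | (ethoxyethynyl)trimethylsilane | CCOC#C[Si](C)(C)C
F7 | step 3 | (trimethylsilyl)ketene | C[Si](C)(C)C=C=O
F8 | step 9 | [2,4-bis(benzyloxy)-6-methylphenoxy]triisopropylsilane | Cc1cc(OCc2ccccc2)cc(OCc2ccccc2)c1O[Si](C(C)C)(C(C)C)C(C)C
F9 | step 9 | [4,6-bis(benzyloxy)-3-bromo-2-methylphenoxy]triisopropylsilane | Cc1c(Br)c(OCc2ccccc2)cc(OCc2ccccc2)c1O[Si](C(C)C)(C(C)C)C(C)C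
F10 | step 9 | [4,6-bis(benzyloxy)-2-methyl-3-(triisopropylsilyloxy)phenyl]lithium | [Li]c1c(C)c(O[Si](C(C)C)(C(C)C)C(C)C)c(OCc2ccccc2)cc1OCc1ccccc1
F11 | step 9 | 2,4-bis(benzyloxy)-6-methyl-5-(triisopropylsilyloxy)benzoic acid | Cc1c(C(=O)O)c(OCc2ccccc2)cc(OCc2ccccc2)c1O[Si](C(C)C)(C(C)C)C(C)C
F12 | step 9 | 2,4-bis(benzyloxy)-5-hydroxy-6-methylbenzoic acid | Cc1c(C(=O)O)c(OCc2ccccc2)cc(OCc2ccccc2)c1O
F13 | step 13 | 3-(benzyloxy)-4-formyl-5-methylphenyl 5-acetoxy-2,4-bis(benzyloxy)-6-methylbenzoate | CC(=O)Oc1c(C)c(C(=O)Oc2cc(C)c(C=O)c(OCc3ccccc3)c2)c(OCc2ccccc2)cc1OCc1ccccc1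
F14 | step 13 | 4-{[5-acetoxy-2,4-bis(benzyloxy)-6-methylbenzoyl]oxy}-2-(benzyloxy)-6-methylbenzoic acid | CC(=O)Oc1c(C)c(C(=O)Oc2cc(C)c(C(=O)O)c(OCc3ccccc3)c2)c(OCc2ccccc2)cc1OCc1ccccc1
F15 | step 13 | benzyl 4-[(4-{[5-acetoxy-2,4-bis(benzyloxy)-6-methylbenzoyl]oxy}-2-(benzyloxy)-6-methylbenzoyl)oxy]-2-hydroxy-6-methylbenzoate | CC(=O)Oc1c(C)c(C(=O)Oc2cc(C)c(C(=O)Oc3cc(C)c(C(=O)OCc4ccccc4)c(O)c3)c(OCc3ccccc3)c2)c(OCc2ccccc2)cc1OCc1ccccc1
A1 | alternative 1 | 6-(2,4-dioxopentyl)-2,2-dimethyl-4H-1,3-dioxin-4-one | CC(=O)CC(=O)CC1=CC(=O)OC(C)(C)O1
A2 | alternative 1 | benzyl 2-(benzyloxy)-4-hydroxy-6-methylbenzoate | Cc1cc(O)cc(OCc2ccccc2)c1C(=O)OCc1ccccc1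
A3 | alternative 1 | 3-(benzyloxy)-4-[(benzyloxy)carbonyl]-5-methylphenyl 3,5,7-trioxooctanoate | CC(=O)CC(=O)CC(=O)CC(=O)Oc1cc(C)c(C(=O)OCc2ccccc2)c(OCc2ccccc2)c1
A4 | alternative 1 | benzyl 2-(benzyloxy)-4-[(2,4-dihydroxy-6-methylbenzoyl)oxy]-6-methylbenzoate | Cc1cc(O)cc(O)c1C(=O)Oc1cc(C)c(C(=O)OCc2ccccc2)c(OCc2ccccc2)c1
A5 | alternative 2 | tert-butyl 3-oxobutanoate | CC(=O)CC(=O)OC(C)(C)C
A6 | alternative 2 | ethyl 2-[(4-methoxybenzyl)oxy]but-2-enoate (either alkene geometry) | CCOC(=O)C(OCc1ccc(OC)cc1)=CC
A7 | alternative 2 | tert-butyl 5-[(4-methoxybenzyl)oxy]-6-methyl-2,4-dioxocyclohexane-1-carboxylate (mixture of diastereomers) | CC1C(OCc2ccc(OC)cc2)C(=O)CC(=O)C1C(=O)OC(C)(C)C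
A8 | alternative 2 | tert-butyl 2,4-dihydroxy-5-[(4-methoxybenzyl)oxy]-6-methylbenzoate | Cc1c(OCc2ccc(OC)cc2)c(O)cc(O)c1C(=O)OC(C)(C)C
A9 | alternative 2 | tert-butyl 2,4-dihydroxy-6-methylbenzoate | Cc1cc(O)cc(O)c1C(=O)OC(C)(C)C
A10 | alternative 3 | {[4-(benzyloxy)furan-2-yl]oxy}(tert-butyl)dimethylsilane | CC(C)(C)[Si](C)(C)Oc1cc(OCc2ccccc2)co1
A11 | alternative 3 | benzyl 2-(benzyloxy)-4-{[2-(benzyloxy)-4-(but-2-ynoyloxy)-6-methylbenzoyl]oxy}-6-methylbenzoate | CC#CC(=O)Oc1cc(C)c(C(=O)Oc2cc(C)c(C(=O)OCc3ccccc3)c(OCc3ccccc3)c2)c(OCc2ccccc2)c1
A12 | alternative 3 | 7-oxabicyclo[2.2.1]hepta-2,5-diene adduct of A10 and A11 (racemic) | CC1=C(C(=O)Oc3cc(C)c(C(=O)Oc4cc(C)c(C(=O)OCc5ccccc5)c(OCc5ccccc5)c4)c(OCc4ccccc4)c3)C2(O[Si](C)(C)C(C)(C)C)C=C(OCc3ccccc3)C1O2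
A13 | alternative 3 | protected tridepside with ring A C2 silyl ether, C4 benzyl ether and free C5 hydroxyl | Cc1c(O)c(OCc2ccccc2)cc(O[Si](C)(C)C(C)(C)C)c1C(=O)Oc1cc(C)c(C(=O)Oc2cc(C)c(C(=O)OCc3ccccc3)c(OCc3ccccc3)c2)c(OCc3ccccc3)c1
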